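The readings stem from a simulated flask for an exercise; scatter was added.

**The trap.** Equal loadings look like equal catalyst, but at 10 mol% of Z the [Z] grows with the charge of E, and X is used faster with it.

| flask | E | Z | remark | time |
|---|---|---|---|---|
| summer | 0.73 M | 6.7 mol% | run made earlier |  |
| dusk | 0.73 M | 5 mol% | run made earlier |  |
| south-west | 0.73 M | 10 mol% |  | 4.0 h |
| north | 0.20 M | 10 mol% |  | 4.0 h |
| north-west | 3.0 M | 10 mol% |  | 4.0 h |
| south | 2.0 M | 10 mol% |  | 4.0 h |
| west | 1.5 M | 10 mol% |  | 4.0 h |

| run | time / h | L / % | E / % |
|---|---|---|---|
| summer | 0.200 | 0 | 71.5 |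
| summer | 0.333 | 1.3 | 67.9 |
| summer | 0.667 | 5.1 | 59.0 |
| summer | 1.33 | 11.1 | 52.4 |
| summer | 2.50 | 25.5 | 38.1 |
| dusk | 0.200 | 0.4 | 72.5 |
| dusk | 0.333 | 1.4 | 67.0 |
| dusk | 0.667 | 4.1 | 63.0 |
| dusk | 1.33 | 9.6 | 55.6 |
| dusk | 2.50 | 18.5 | 44.9 |

(standard deviation of a reading: 1 percentage point)

- the flasks put in order of amount of L, in percent of the E charged, best first, at 4.0 h (south-west / north / north-west / south / west)
- the amount of L, in percent of the E charged of the flask you put first, at 4.0 h
- the amount of L, in percent of the E charged of the flask you put last, at 4.0 h

- for L the Q are counted in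
- as a solid, counted per litre of solution: E, Q
- reactions considered so far: X + Z -> J; G -> Z + L; Q <-> L; E <-> X; J <-> G
- at the start none of E is in solution
- what has only dissolved of E counts as not reacted

**The readings.** In the summer run, late E and L leave 36.4% of the charge unaccounted for. We read this as dissolved, J and G counted in, and take [X] as about 0.266 M. The steady climb of L spends that store with a lifetime of 3.27 h, a pseudo-first-order loss of X. The climb in summer is 1.42 times that in dusk, while the loading ratio is 1.34, so we scale the pace with [Z].

**The count.** North gets 0.500 as its lifetimes count, the asked time over the lifetime of X at the [Z] of that flask. Its charge of 0.20 M lies below the 0.266 M that dissolves, so north gets no refill, X simply decays, and we expect 39.4% of L.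

**One number?** Not where solid stands, since it refills the solution. There L follows the steady climb, and a second ratio trims it: the dissolving time, 0.131 h from the first summer reading, over the lifetime of X. This ratio is 0.0597 in south-west and 0.246 in north-west. Dividing the climb by one plus this ratio, we reckon 62.7% for south-west and 53.3% for north-west. Our order therefore runs from the smallest solid charge upward, with north last.

**The forecast.** The forecast said north-west > south > west > south-west > north, with 60% and 49%, holding that “More charge keeps saturation longest”.

**The result.** The flasks give south-west > west > south > north-west > north, with 60.0% and 41.4%.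

    X + Z → J (k = 0.134 /M/min)
    G → Z + L (k = 0.277 /min)
    Q ⇌ L, rate k3*(cs3 - [L]) while solid is left; crystals form when [L] > cs3 (solubility = 50.0 mM, k = 0.327 /min)
    E ⇌ X, rate k4*(cs4 - [X]) while solid is left; crystals form when [X] > cs4 (solubility = 0.260 M, k = 0.113 /min)
    J ⇌ G (K = 1.21, k = 2.33 /min)

**North's wait.** North stands at 41.4%, against our 39.4%, because 0.500 lifetimes is a short wait: read at 40.0 h instead, the same flask gives 99.8%. A neighbour of north with 2.5 mol% of Z has a count of 0.125, which gives 11.8% of L; computed, it gives 12.2%.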